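**Plan**

- The retrosynthesis cuts the two aryl–CH2 bonds of the target, C8–CH2 on ring A and C5'–CH2 on ring B. Each prenylated carbon sits ortho to a phenolic oxygen (C8 beside O7, C5' beside O4'), and the 7-OH and 4'-OH are the two most acidic hydroxyls of the 5,7,3',4'-tetrahydroxyflavone core. Both C5 units can therefore be placed on oxygen first, as 1,1-dimethylallyl ethers.
- In the forward direction no ring is built: rings A, C and B come intact from luteolin. O7 and O4' are alkylated with a tertiary propargyl chloride, both alkynes are semi-hydrogenated, and one thermal operation moves both allyl groups from oxygen to carbon with allylic inversion.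
- There is no stereochemistry to control: the target has no stereocentre, each new olefin ends in two methyl groups, and the sp3 carbons of the dienone stage disappear on enolisation.

Key step: step 3

Remark on the chemistry: alkylation of the tetrahydroxyflavone is assumed to follow the usual reactivity order 7-OH > 4'-OH > 3'-OH > 5-OH (the 5-OH is chelated to the C4 carbonyl).

**Route**

Step 1
Reactants: 1 luteolin (5,7,3',4'-tetrahydroxyflavone); 2 3-chloro-3-methylbut-1-yne
Product: 3 luteolin 7,4'-bis(2-methylbut-3-yn-2-yl) ether (5-hydroxy-2-[3-hydroxy-4-(2-methylbut-3-yn-2-yloxy)phenyl]-7-(2-methylbut-3-yn-2-yloxy)-4H-chromen-4-one)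
Conditions: 2 (2.2 equiv), DBU (2.4 equiv), CuCl2·2H2O (1 mol %), MeCN/DMF, −5 to 0 °C
Reagents that add atoms: none
Why: This is a copper-catalysed propargylic O-alkylation of phenols, in which the copper acetylide of 2 ionises to an allenylidene-type electrophile that is captured at its tertiary carbon by the two phenoxides that two equivalents of DBU generate, O7 and O4' (both conjugated to the C4 carbonyl), while the 5-OH stays locked in its hydrogen bond and the less acidic 3'-OH, soon shielded by the neighbouring tertiary ether, should be left alone.

Step 2
Reactants: 3 luteolin 7,4'-bis(2-methylbut-3-yn-2-yl) ether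
Product: 4 luteolin 7,4'-bis(2-methylbut-3-en-2-yl) ether (5-hydroxy-2-[3-hydroxy-4-(2-methylbut-3-en-2-yloxy)phenyl]-7-(2-methylbut-3-en-2-yloxy)-4H-chromen-4-one)
Conditions: H2 (1 atm, stopped after 2 equiv), Pd/CaCO3 poisoned with Pb(OAc)2, quinoline, EtOAc, rt
Reagents that add atoms: none
Why: In this Lindlar semi-hydrogenation the lead- and quinoline-poisoned palladium surface adds one equivalent of H2 to each terminal alkyne and releases the vinyl group, leaving the flavone C2=C3 bond, the aryl C–O bonds and the free phenols untouched at room temperature and neutral pH, where the tertiary allyl ethers neither ionise nor rearrange.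

Step 3
Reactants: 4 luteolin 7,4'-bis(2-methylbut-3-en-2-yl) ether
Product: 6 Epimedokoreanin B, via bis-dienone 5 (not isolated)
Conditions: PhNEt2 (degassed), 130–140 °C, Ar
Reagents that add atoms: none
Why: Each ether should undergo a concerted, suprafacial [3,3] sigmatropic shift through a chair-like six-membered transition state in which the O–CMe2 bond breaks while the terminal CH2 bonds to the ortho carbon (C8 on ring A, C5' on ring B), so the 1,1-dimethylallyl group arrives as a 3-methylbut-2-enyl group, and the dienone 5 then enolises to the phenols. This is the aromatic Claisen rearrangement of aryl 1,1-dimethylallyl ethers, the standard entry to ortho-prenylphenols and 8-prenylated 5-hydroxyflavonoids. No ring is closed and no stereocentre remains, because the sp3 carbons C8 and C5' of 5 are flattened on enolisation and each new olefin carries two identical methyl groups. The selectivity needed is C8 over C6 on ring A, and it should come from the chelate between the 5-OH and the C4 carbonyl, which fixes the bond alternation of ring A so that C7–C8 has more double-bond character than C6–C7 and is the kinetically preferred terminus. On ring B a shift to C3' would give a dienone whose quaternary carbon bears oxygen and cannot enolise, so it can only revert and all material should drain through C5'. The geminal methyl groups lower the barrier enough for 130–140 °C, and the basic amine solvent suppresses acid-catalysed addition of the new phenols to the prenyl double bonds.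

**Compound list**

1 | luteolin (5,7,3',4'-tetrahydroxyflavone) | O=c1cc(-c2ccc(O)c(O)c2)oc2cc(O)cc(O)c12 | starting material
2 | 3-chloro-3-methylbut-1-yne | C#CC(C)(C)Cl | starting material
3 | luteolin 7,4'-bis(2-methylbut-3-yn-2-yl) ether | C#CC(C)(C)Oc1cc(O)c2c(=O)cc(-c3ccc(OC(C)(C)C#C)c(O)c3)oc2c1 | intermediate
4 | luteolin 7,4'-bis(2-methylbut-3-en-2-yl) ether | C=CC(C)(C)Oc1cc(O)c2c(=O)cc(-c3ccc(OC(C)(C)C=C)c(O)c3)oc2c1 | intermediate
5 | bis-dienone (ring A as 5-hydroxy-7-oxo-8-prenyl-7,8-dihydro form, ring B as 3'-hydroxy-4'-oxo-5'-prenyl-4',5'-dihydro form; not isolated, configuration at C8 and C5' undefined and transient) | O=C1C=C(O)C2=C(OC(C3=CC(CC=C(C)C)C(=O)C(O)=C3)=CC2=O)C1CC=C(C)C | intermediate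
6 | Epimedokoreanin B (2-[3,4-dihydroxy-5-(3-methylbut-2-enyl)phenyl]-5,7-dihydroxy-8-(3-methylbut-2-enyl)-4H-chromen-4-one) | CC(C)=CCc1cc(-c2cc(=O)c3c(O)cc(O)c(CC=C(C)C)c3o2)cc(O)c1O | target

**Step count**

Total steps: 3. Longest linear sequence: 3 steps (1 → 3 → 4 → 6).

**Steps most likely to fail**

1. Step 3 (double Claisen rearrangement). Part of the ring A allyl group may migrate to C6. At the temperature needed, the freshly liberated 7-OH and 4'-OH may add across the neighbouring prenyl double bonds, or the tertiary ethers may ionise and lose isoprene. The fallback sets out from 4 and is an acylative Claisen rearrangement. Compound 4 is heated in PhNEt2 with butanoic anhydride, so that each phenol is esterified as soon as it is unmasked and the kinetic C8 product is frozen before it can react further. The chelated 5-OH resists uncatalysed acylation, so the bias toward C8 should be kept. This should give 7,3',4'-tri-O-butanoyl-epimedokoreanin B F1. Less completely acylated material converges in the next operation, in which the esters are removed with K2CO3 in degassed MeOH at 0 °C. The route is rejoined at 6.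

2. Step 1 (bis-propargylation). Discrimination between the 4'-OH and the 3'-OH may be incomplete, giving alkylation at O3' or a third alkylation. The fallback sets out from 1 and replaces direct alkylation by alkylative de-acetylation. Luteolin is peracetylated (Ac2O, pyridine) to luteolin 5,7,3',4'-tetraacetate F2. F2 is heated with 2, K2CO3, KI and a trace of CuCl2·2H2O in acetone. Under these conditions the acetates of the two most acidic phenols (7, then 4') are cleaved first and the liberated phenoxides are trapped as ethers, giving 5,3'-di-O-acetyl-luteolin 7,4'-bis(2-methylbut-3-yn-2-yl) ether F3. Methanolysis of the two remaining acetates (K2CO3, MeOH, rt) rejoins the route at 3.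

3. Step 2 (semi-hydrogenation). Hydrogen uptake may run past the alkene stage to the saturated tert-pentyl ethers, or the allylic C–O bonds may be hydrogenolysed. The fallback sets out from 1 and avoids the alkyne stage by a Tsuji–Trost O-allylation. tert-Butyl 2-methylbut-3-en-2-yl carbonate F4 is prepared from 2-methylbut-3-en-2-ol and Boc2O. It is coupled with luteolin under catalysis by zerovalent palladium (Pd(PPh3)4, THF, 0 °C). The phenoxides should attack the more substituted terminus of the π-allyl complex and give the branched tertiary ethers directly, with the same preference for O7 and O4'. The route is rejoined at 4.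

Further compounds
F1 | step 3 | 7,3',4'-tri-O-butanoyl-epimedokoreanin B | CC(C)=CCc1cc(-c2cc(=O)c3c(O)cc(OC(=O)CCC)c(CC=C(C)C)c3o2)cc(OC(=O)CCC)c1OC(=O)CCC
F2 | step 1 | luteolin 5,7,3',4'-tetraacetate | CC(=O)Oc1cc(OC(C)=O)c2c(=O)cc(-c3ccc(OC(C)=O)c(OC(C)=O)c3)oc2c1
F3 | step 1 | 5,3'-di-O-acetyl-luteolin 7,4'-bis(2-methylbut-3-yn-2-yl) ether | C#CC(C)(C)Oc1cc(OC(C)=O)c2c(=O)cc(-c3ccc(OC(C)(C)C#C)c(OC(C)=O)c3)oc2c1
F4 | step 2 | tert-butyl 2-methylbut-3-en-2-yl carbonate | C=CC(C)(C)OC(=O)OC(C)(C)C
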